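**Retrosynthetic overview**
1. The target is read as a labdane trans-decalin (rings A and B, C1–C10, with C18 as methyl ester, 6α-OH and 8α-OH), an (E)-C13=C14 alkene, the carbinol C15 and a butenolide (ring C: O1', C2'=O, C3', C4'-methyl, C5'-H). C15 and C5' are joined in a syn 15S,5'S array.
2. Key disconnection: the C4'–C5' bond of ring C. It leads back to the acyclic, stereochemically blank keto ester 18, a (but-2-ynoyloxy)methyl enone. Base-triggered 5-endo-dig ring closure and asymmetric transfer hydrogenation with dynamic kinetic resolution run in one flask and create ring C, C15 and C5'.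
3. Enabling feature: C5' is a CH held between the ring oxygen O1', the vinylogous ester C4'=C3'–C2'=O and C15. With C15 at the ketone level it is acidic enough to act as the carbon nucleophile towards the alkynoate β-carbon (the future C4'). Once ring C exists, it epimerises freely through an aromatic 2-oxidofuran.
4. 18 is cut at C14–C15 into alkenyl iodide 12 and aldehyde 16 (Nozaki–Hiyama–Kishi coupling, then MnO2). The (E)-alkene comes from carboalumination of alkyne 10.
5. Order of rings: A and B are bought with (+)-larixol. A temporary oxirane (C8, C17) and a temporary C18–O–C6 ring (ether, then lactone, made by a 6α-alkoxyl radical C–H functionalisation that sets C4) are built in steps 2 to 4 and opened in step 6. Ring C is closed last.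

Key step: step 13

Assumption: (+)-larixol (labda-8(17),14-diene-6α,13S-diol) is taken as a purchasable chiral-pool diterpene. Atom numbers follow the labdane skeleton, and primed numbers denote the butenolide ring as defined above.

**Step 1**
Reactants: 1 (+)-larixol
Product: 2 hydroxy ketone (6α-hydroxy-14,15-dinorlabd-8(17)-en-13-one)
Conditions: KMnO4, acetone/H2O, 0 °C to rt
Reagents that add atoms: none
Why: Permanganate degradation of a tertiary vinyl carbinol (dihydroxylation of the monosubstituted C14=C15 alkene followed by glycol-type cleavage of C13–C14) should leave the C13 methyl ketone, the hindered exocyclic C8=C17 alkene and the equatorial 6α-alcohol being attacked more slowly, and no ring stereocentre is touched.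

**Step 2**
Reactants: 2 hydroxy ketone
Product: 3 epoxy ketone (8α,17-epoxy-6α-hydroxy-14,15-dinorlabdan-13-one)
Conditions: mCPBA, CH2Cl2, 0 °C
Reagents that add atoms: mCPBA, O=C(OO)c1cccc(Cl)c1
Why: Prilezhaev epoxidation of the 1,1-disubstituted alkene should take place from the α face, because the β face of C8 is screened by the syn-axial C10 methyl group, so that the new C8–O bond is α (equatorial) as in the target.

**Step 3**
Reactants: 3 epoxy ketone
Product: 4 bridged ether (6α,18:8α,17-diepoxy-14,15-dinorlabdan-13-one)
Conditions: PhI(OAc)2, I2, cyclohexane/CH2Cl2, hν (tungsten lamp), rt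
Reagents that add atoms: none
Why: Suárez hypoiodite reaction: the 6α-alkoxyl radical abstracts hydrogen through a six-membered transition state (1,5-hydrogen atom transfer) from the equatorial 4α-methyl group, whose C–C bond runs parallel to the C6–O bond, and iodination and displacement close the tetrahydrofuran, which desymmetrises the gem-dimethyl group and so sets C4, the axial 4β-methyl group being out of reach.

**Step 4**
Reactants: 4 bridged ether
Product: 5 epoxy keto lactone (8α,17-epoxy-13-oxo-14,15-dinorlabdan-18,6α-olide)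
Conditions: RuCl3·xH2O (cat.), NaIO4, MeCN/EtOAc/H2O, rt
Reagents that add atoms: NaIO4 (oxygen source, relayed by RuO4), [Na+].[O-]I(=O)(=O)=O
Why: RuO4 oxidation of a cyclic ether to a lactone should attack the exposed O–CH2 group (C18) and not the O–CH at C6, whose axial β hydrogen lies between the two axial methyl groups, while ketone and oxirane are inert to this oxidant.

**Step 5**
Reactants: 5 epoxy keto lactone
Product: 7 alkynyl epoxy lactone (8α,17-epoxy-14,15-dinorlabd-13(16)-yn-18,6α-olide), via enol phosphate 6 (not isolated)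
Conditions: LDA, THF, −78 °C; ClP(O)(OEt)2, −78 to 0 °C; LDA (excess), −78 to 0 °C; aq NH4Cl
Reagents that add atoms: diethyl chlorophosphate, CCOP(=O)(Cl)OCC (its atoms are found in 6 only and leave again on the way to 7)
Why: Negishi conversion of a methyl ketone into a terminal alkyne by kinetic deprotonation at the methyl group, O-phosphorylation and base-induced elimination of diethyl phosphate, feasible here because the lactone has no α hydrogen and masks both the 6-hydroxyl group and the acid, so that no other acidic site is present.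

**Step 6**
Reactants: 7 alkynyl epoxy lactone
Product: 9 dihydroxy acid (6α,8α-dihydroxy-14,15-dinorlabd-13(16)-yn-18-oic acid), via lithium carboxylate 8 (not isolated)
Conditions: LiOH, THF/H2O, rt; evaporation, toluene azeotrope; LiEt3BH, THF, 0 °C to rt; cold dilute HCl (pH 4–5)
Reagents that add atoms: lithium hydroxide, [Li+].[OH-]
Why: Saponification of the doubly trans-fused and therefore strained γ-lactone gives a carboxylate that hydride does not reduce, so that LiEt3BH can open the oxirane by SN2 attack at the primary C17, which leaves the C8–O bond untouched and turns C17 into the axial 8β-methyl group (8α-OH retained from step 2).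

**Step 7**
Reactants: 9 dihydroxy acid
Product: 10 alkynyl methyl ester (methyl 6α,8α-dihydroxy-14,15-dinorlabd-13(16)-yn-18-oate)
Conditions: MeI, K2CO3, DMF, rt
Reagents that add atoms: iodomethane, [CH3]I
Why: SN2 O-alkylation of the carboxylate with MeI forms the hindered ester without any attack at the neopentyl-type carbonyl carbon and leaves both alcohols and the alkyne untouched.

**Step 8**
Reactants: 10 alkynyl methyl ester
Product: 12 alkenyl iodide (methyl (13E)-14-iodo-6α,8α-dihydroxy-15-norlabd-13-en-18-oate), via alkenylalane 11 (not isolated)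
Conditions: Me3Al (excess), Cp2ZrCl2 (cat.), CH2Cl2, 0 °C to rt; I2, THF, −30 °C; aqueous work-up
Reagents that add atoms: trimethylaluminium, C[Al](C)C; iodine, [I][I]
Why: Negishi zirconium-catalysed carboalumination adds methyl and aluminium syn across the terminal alkyne with aluminium at the terminus (the two hydroxyl groups being held as aluminium alkoxides), and iodinolysis with retention should give only the (E)-trisubstituted alkenyl iodide.

**Step 9**
Reactants: 13 but-2-ynoic acid; 14 2,2-dimethoxyethanol
Product: 15 2,2-dimethoxyethyl but-2-ynoate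
Conditions: N,N'-dicyclohexylcarbodiimide, DMAP (cat.), CH2Cl2, 0 °C to rt
Reagents that add atoms: none
Why: Steglich esterification couples the acid and the primary alcohol under neutral conditions that do not isomerise the alkynoate to the allenoate.

**Step 10**
Reactants: 15 2,2-dimethoxyethyl but-2-ynoate
Product: 16 2-oxoethyl but-2-ynoate
Conditions: TFA/H2O, CH2Cl2, 0 °C to rt
Reagents that add atoms: water, O
Why: Acid-catalysed acetal hydrolysis releases the aldehyde while ester and conjugated alkyne stay intact, and the aldehyde is used crude to avoid hydrate and oligomer formation.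

**Step 11**
Reactants: 12 alkenyl iodide; 16 2-oxoethyl but-2-ynoate
Product: 17 allylic alcohol (methyl (13E)-15-[(but-2-ynoyloxy)methyl]-6α,8α,15-trihydroxylabd-13-en-18-oate as both C15 epimers)
Conditions: CrCl2 (excess), NiCl2 (cat.), DMSO, rt
Reagents that add atoms: none
Why: Nozaki–Hiyama–Kishi coupling (oxidative addition of the alkenyl iodide to zerovalent nickel, transmetalation to chromium and chemoselective addition to the aldehyde with retention of the (E) geometry) tolerates free hydroxyl groups and esters, and the lack of control at C15 is irrelevant because this centre is erased in step 12.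

**Step 12**
Reactants: 17 allylic alcohol
Product: 18 alkynoate enone (methyl (13E)-15-[(but-2-ynoyloxy)methyl]-6α,8α-dihydroxy-15-oxolabd-13-en-18-oate)
Conditions: MnO2, CH2Cl2, rt
Reagents that add atoms: none
Why: MnO2 oxidises only the allylic alcohol, so both C15 epimers converge on one enone while the saturated 6α-alcohol and the tertiary 8α-alcohol remain.

**Step 13**
Reactants: 18 alkynoate enone
Product: 20 CNP0104474.1 (methyl (13E,15S)-6α,8α,15-trihydroxy-15-[(2S)-3-methyl-5-oxo-2,5-dihydrofuran-2-yl]labd-13-en-18-oate), via acylbutenolide 19 (not isolated)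
Conditions: DBU (1.2 equiv), MeCN, 0 °C to rt; then, same flask, HCO2H/Et3N (5:2), RuCl[(R,R)-TsDPEN](p-cymene) (cat.), rt
Reagents that add atoms: none
Why: Proposed new method: DBU removes one of the two C5' hydrogens of 18 (α to the C15 ketone and to the acyloxy oxygen), the enolate carbon adds to the alkynoate β-carbon C4' (directly or after base-induced alkynoate–allenoate isomerisation) and proton shifts deliver 19 as its aromatic 2-oxidofuran salt, which the formic acid buffer then releases as a ketone whose C5' epimers interconvert fast through that same anion while the ruthenium hydride reduces C15=O. The closest known reaction types are the base-mediated endo-dig intramolecular Michael addition of stabilised carbanions to conjugated alkynones and alkynoates, the 5-endo-dig closure of α'-hydroxy ynones to 3(2H)-furanones, and the Noyori–Ikariya transfer hydrogenation with dynamic kinetic resolution of α-alkoxy β-keto esters (aryl and alkenyl ketones) to syn-1,2-diol derivatives, of which 19 is the vinylogue. The butenolide ring is closed in the 5-endo-dig mode by the C4'–C5' bond from the s-cis ester rotamer, the nucleophile entering the in-plane π* orbital of the alkyne, and the closure is made irreversible by formation of the acyl-stabilised furanolate. C15 is set by the catalyst: with the (R,R)-TsDPEN ligand the alkenyl group takes the place that aryl groups take under the η6-arene (CH/π contact), so hydride reaches the face that gives 15S. C5' is set by the dynamic kinetic resolution, since of the two equilibrating epimers the one whose Felkin–Anh face (C5'–O1' bond anti to the incoming hydride) coincides with the face chosen by the catalyst is reduced faster, which gives the syn 15S,5'S pair. The step needs C- over O-cyclisation, 1,2- over 1,4-reduction and reduction of the right tautomer, secured in turn by ring size (O-attack would need a seven-membered ring), by the fully substituted β-carbon C13 of the enone, and by the fact that only the 2(5H)-furanone tautomer carries a non-conjugated, inductively activated ketone.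

**Compound list**
1 | (+)-larixol, labda-8(17),14-diene-6α,13S-diol | CC1(C)CCC[C@@]2(C)[C@H]1[C@@H](O)CC(=C)[C@@H]2CC[C@](C)(O)C=C | starting material
2 | 6α-hydroxy-14,15-dinorlabd-8(17)-en-13-one | CC1(C)CCC[C@@]2(C)[C@H]1[C@@H](O)CC(=C)[C@@H]2CCC(C)=O | intermediate
3 | 8α,17-epoxy-6α-hydroxy-14,15-dinorlabdan-13-one | CC1(C)CCC[C@@]2(C)[C@H]1[C@@H](O)C[C@@]3(OC3)[C@@H]2CCC(C)=O | intermediate
4 | 6α,18:8α,17-diepoxy-14,15-dinorlabdan-13-one | C4[C@]1(C)CCC[C@@]2(C)[C@H]1[C@@H](O4)C[C@@]3(OC3)[C@@H]2CCC(C)=O | intermediate
5 | 8α,17-epoxy-13-oxo-14,15-dinorlabdan-18,6α-olide | O=C4[C@]1(C)CCC[C@@]2(C)[C@H]1[C@@H](O4)C[C@@]3(OC3)[C@@H]2CCC(C)=O | intermediate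
6 | terminal diethyl enol phosphate of 5 (not isolated) | O=C4[C@]1(C)CCC[C@@]2(C)[C@H]1[C@@H](O4)C[C@@]3(OC3)[C@@H]2CCC(=C)OP(=O)(OCC)OCC | intermediate
7 | 8α,17-epoxy-14,15-dinorlabd-13(16)-yn-18,6α-olide | O=C4[C@]1(C)CCC[C@@]2(C)[C@H]1[C@@H](O4)C[C@@]3(OC3)[C@@H]2CCC#C | intermediate
8 | lithium 8α,17-epoxy-6α-hydroxy-14,15-dinorlabd-13(16)-yn-18-oate (not isolated) | [Li+].[O-]C(=O)[C@]1(C)CCC[C@@]2(C)[C@H]1[C@@H](O)C[C@@]3(OC3)[C@@H]2CCC#C | intermediate
9 | 6α,8α-dihydroxy-14,15-dinorlabd-13(16)-yn-18-oic acid | OC(=O)[C@]1(C)CCC[C@@]2(C)[C@H]1[C@@H](O)C[C@@](C)(O)[C@@H]2CCC#C | intermediate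
10 | methyl 6α,8α-dihydroxy-14,15-dinorlabd-13(16)-yn-18-oate | COC(=O)[C@]1(C)CCC[C@@]2(C)[C@H]1[C@@H](O)C[C@@](C)(O)[C@@H]2CCC#C | intermediate
11 | (E)-alkenyl(dimethyl)alane with both hydroxyl groups as dimethylaluminium alkoxides (not isolated) | COC(=O)[C@]1(C)CCC[C@@]2(C)[C@H]1[C@@H](O[Al](C)C)C[C@@](C)(O[Al](C)C)[C@@H]2CC/C(C)=C/[Al](C)C | intermediate
12 | methyl (13E)-14-iodo-6α,8α-dihydroxy-15-norlabd-13-en-18-oate | COC(=O)[C@]1(C)CCC[C@@]2(C)[C@H]1[C@@H](O)C[C@@](C)(O)[C@@H]2CC/C(C)=C/I | intermediate
13 | but-2-ynoic acid | CC#CC(=O)O | starting material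
14 | 2,2-dimethoxyethanol | COC(CO)OC | starting material
15 | 2,2-dimethoxyethyl but-2-ynoate | CC#CC(=O)OCC(OC)OC | intermediate
16 | 2-oxoethyl but-2-ynoate | CC#CC(=O)OCC=O | intermediate
17 | methyl (13E)-15-[(but-2-ynoyloxy)methyl]-6α,8α,15-trihydroxylabd-13-en-18-oate, both C15 epimers | COC(=O)[C@]1(C)CCC[C@@]2(C)[C@H]1[C@@H](O)C[C@@](C)(O)[C@@H]2CC/C(C)=C/C(O)COC(=O)C#CC | intermediate
18 | methyl (13E)-15-[(but-2-ynoyloxy)methyl]-6α,8α-dihydroxy-15-oxolabd-13-en-18-oate | COC(=O)[C@]1(C)CCC[C@@]2(C)[C@H]1[C@@H](O)C[C@@](C)(O)[C@@H]2CC/C(C)=C/C(=O)COC(=O)C#CC | intermediate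
19 | methyl (13E)-6α,8α-dihydroxy-15-(3-methyl-5-oxo-2,5-dihydrofuran-2-yl)-15-oxolabd-13-en-18-oate, C5' epimers in fast exchange (not isolated) | COC(=O)[C@]1(C)CCC[C@@]2(C)[C@H]1[C@@H](O)C[C@@](C)(O)[C@@H]2CC/C(C)=C/C(=O)C1OC(=O)C=C1C | intermediate
20 | CNP0104474.1, methyl (13E,15S)-6α,8α,15-trihydroxy-15-[(2S)-3-methyl-5-oxo-2,5-dihydrofuran-2-yl]labd-13-en-18-oate | COC(=O)[C@]1(C)CCC[C@@]2(C)[C@H]1[C@@H](O)C[C@@](C)(O)[C@@H]2CC/C(C)=C/[C@H](O)[C@H]1OC(=O)C=C1C | target

**Totals**
Total step count: 13.
Longest linear sequence: 11 steps (steps 1 to 8 and 11 to 13, from 1).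

**Steps most likely to fail**

Step 13 (new method).
- What may go wrong: intermolecular addition of the enolate to the alkynoate or allenoate may outrun the in-plane ring closure. γ-Deprotonation may erode the (E) geometry. Hydride transfer may lose its facial or epimer selectivity.
- Fallback: it uses known chemistry, sets out from 12 and comes back at 20.
- Reductive carbonylation of 12 (CO, Bu3SnH, Pd(PPh3)4, THF, 50 °C) would give the enal methyl (13E)-6α,8α-dihydroxy-15-oxolabd-13-en-18-oate F1.
- Commercial 4-methylfuran-2(5H)-one would be silylated (TMSOTf, Et3N, CH2Cl2, 0 °C) to 4-methyl-2-(trimethylsilyloxy)furan F2.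
- A catalytic enantioselective vinylogous Mukaiyama aldol addition of F2 to F1 would form the C15–C5' bond. It would use Ti(OiPr)4 with the BINOL antipode that leads to 15S, in Et2O at −20 °C. This reaction class is syn(threo)-selective under Lewis acid conditions. It would give the 15-O-trimethylsilyl ether of 20 F3, and dilute HCl in THF would release 20.

Step 3.
- What may go wrong: closure of the primary C18 iodide to the doubly trans-fused ether may lag behind renewed hypoiodite formation, or behind β-scission of the C5–C6 bond. The oxidation level at C18 would then become non-uniform.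
- Fallback: it sets out from 3 and comes back at 5, and so replaces steps 3 and 4.
- Nitrosation (NOCl, pyridine, −20 °C) would give 8α,17-epoxy-13-oxo-14,15-dinorlabdan-6α-yl nitrite F4.
- Barton nitrite photolysis (hν, toluene, 0 °C) uses the same hydrogen transfer but traps the C18 radical with NO, so that no strained ring has to close. After tautomerisation it would give the (E)-oxime of 8α,17-epoxy-6α-hydroxy-13-oxo-14,15-dinorlabdan-18-al F5.
- Transoximation with aqueous glyoxylic acid would free the aldehyde, which should close to the lactol 6α,18:8α,17-diepoxy-18-hydroxy-14,15-dinorlabdan-13-one F6.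
- Oxidation with Pr4N[RuO4] and N-methylmorpholine N-oxide would give 5.

Step 11.
- What may go wrong: electron transfer from divalent chromium to the conjugated alkynoate, nickel-mediated carbometalation of that alkyne, or a 1,2-acyl shift within the chromium alkoxide may consume the coupling partners.
- Fallback: it sets out from 12 and comes back at 18, and brings in the alkynoate only after the C–C coupling.
- Nozaki–Hiyama–Kishi coupling of 12 with commercial (tert-butyldimethylsilyloxy)acetaldehyde (CrCl2, NiCl2, DMSO) would give methyl (13E)-15-[(tert-butyldimethylsilyloxy)methyl]-6α,8α,15-trihydroxylabd-13-en-18-oate F7.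
- MnO2 would give methyl (13E)-15-[(tert-butyldimethylsilyloxy)methyl]-6α,8α-dihydroxy-15-oxolabd-13-en-18-oate F8.
- HF·pyridine would give methyl (13E)-6α,8α-dihydroxy-15-(hydroxymethyl)-15-oxolabd-13-en-18-oate F9.
- Steglich esterification of the only unhindered primary hydroxyl group with 13 (N,N'-dicyclohexylcarbodiimide, DMAP, CH2Cl2, 0 °C) would give 18.

**Further compounds**
F1 | step 13 | methyl (13E)-6α,8α-dihydroxy-15-oxolabd-13-en-18-oate | COC(=O)[C@]1(C)CCC[C@@]2(C)[C@H]1[C@@H](O)C[C@@](C)(O)[C@@H]2CC/C(C)=C/C=O
F2 | step 13 | 4-methyl-2-(trimethylsilyloxy)furan | Cc1coc(O[Si](C)(C)C)c1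
F3 | step 13 | 15-O-trimethylsilyl ether of 20 | COC(=O)[C@]1(C)CCC[C@@]2(C)[C@H]1[C@@H](O)C[C@@](C)(O)[C@@H]2CC/C(C)=C/[C@H](O[Si](C)(C)C)[C@H]1OC(=O)C=C1C
F4 | step 3 | 8α,17-epoxy-13-oxo-14,15-dinorlabdan-6α-yl nitrite | CC1(C)CCC[C@@]2(C)[C@H]1[C@@H](ON=O)C[C@@]3(OC3)[C@@H]2CCC(C)=O
F5 | step 3 | (E)-oxime of 8α,17-epoxy-6α-hydroxy-13-oxo-14,15-dinorlabdan-18-al | O/N=C/[C@]1(C)CCC[C@@]2(C)[C@H]1[C@@H](O)C[C@@]3(OC3)[C@@H]2CCC(C)=O
F6 | step 3 | 6α,18:8α,17-diepoxy-18-hydroxy-14,15-dinorlabdan-13-one (C18 epimers) | OC4[C@]1(C)CCC[C@@]2(C)[C@H]1[C@@H](O4)C[C@@]3(OC3)[C@@H]2CCC(C)=O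
F7 | step 11 | methyl (13E)-15-[(tert-butyldimethylsilyloxy)methyl]-6α,8α,15-trihydroxylabd-13-en-18-oate (C15 epimers) | COC(=O)[C@]1(C)CCC[C@@]2(C)[C@H]1[C@@H](O)C[C@@](C)(O)[C@@H]2CC/C(C)=C/C(O)CO[Si](C)(C)C(C)(C)C
F8 | step 11 | methyl (13E)-15-[(tert-butyldimethylsilyloxy)methyl]-6α,8α-dihydroxy-15-oxolabd-13-en-18-oate | COC(=O)[C@]1(C)CCC[C@@]2(C)[C@H]1[C@@H](O)C[C@@](C)(O)[C@@H]2CC/C(C)=C/C(=O)CO[Si](C)(C)C(C)(C)C
F9 | step 11 | methyl (13E)-6α,8α-dihydroxy-15-(hydroxymethyl)-15-oxolabd-13-en-18-oate | COC(=O)[C@]1(C)CCC[C@@]2(C)[C@H]1[C@@H](O)C[C@@](C)(O)[C@@H]2CC/C(C)=C/C(=O)CO
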